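I decided to count turnovers of the intermediate and fit nothing.

| flask | substrate | coupling partner | protic impurity | remark | time |
|---|---|---|---|---|---|
| grey | 0.020 M | 0.080 M | 1 mM | run made earlier |  |
| red | 0.020 M | 0.040 M | 1 mM | run made earlier |  |
| west | 0.020 M | 0.0800 M (fed, over 6.40 min) | 1.00 mM | a stirred flask in which coupling partner is dosed at a steady rate over 6.40 min without added volume, worked up at 8.0 min | 8.0 min |
| north-west | 0.020 M (fed, over 6.40 min) | 0.0800 M | 1.00 mM | a stirred flask in which substrate is dosed at a steady rate over 6.40 min without added volume, worked up at 8.0 min | 8.0 min |
| north-east | 0.020 M | 0.0800 M | 1.00 mM | a single well-mixed tank run continuously and read at steady state, 8.0 min in it on average |  |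
| south-east | 0.020 M | 0.0800 M | 1.00 mM | everything together in a closed stirred flask, run for 8.0 min | 8.0 min |

grey run (percent of the substrate charged)

| time / min | intermediate / % | target / % |
|---|---|---|
| 1.33 | 71 | 21 |
| 2.50 | 54 | 39 |
| 4.00 | 39 | 48 |
| 5.00 | 33 | 49 |

red run (percent of the substrate charged)

| time / s | intermediate / % | target / % |
|---|---|---|
| 12.0 | 23 | 3 |
| 25.0 | 38 | 2 |
| 40.0 | 47 | 6 |
| 50.0 | 53 | 8 |

(each reading ± 2 percentage points)

- the stated concentrations are those of everything mixed, before any reaction; amounts are the same in each set-up
- what was read earlier has a scatter of 2 percentage points, one standard deviation
- the feed brings no volume worth counting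
- the earlier runs were made in a closed, stirred flask
- a reading or a percentage of target counts all its forms, free or not

- the set-up with the highest amount of intermediate at the outlet or at the end, in percent of the substrate put in ("none" if the first two lie within 2 percentage points) (west / north-west / north-east / south-east / none)
- amount of intermediate at the outlet or at the end, in percent of the substrate put in, west
- amount of intermediate at the outlet or at the end, in percent of the substrate put in, north-west
- amount of intermediate at the outlet or at the end, in percent of the substrate put in, north-east
- amount of intermediate at the outlet or at the end, in percent of the substrate put in, south-east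

1. South-east has the charges of the grey run, where substrate is the limiting reagent and partner stands at 4.00 times its charge. So I read grey for south-east.

2. Between grey's first and third readings, the intermediate fell at 0.224 min⁻¹. I call this first-order rate the turnover rate. Turnovers are this rate times the time held.

3. My rule of thumb took formation as instant. A closed flask keeps exp(−turnovers), and a tank keeps 1/(1 + turnovers).

4. South-east counts 1.80 turnovers, so it keeps 16.6 %. The tank, at the same average time, keeps 35.8 %.

5. In north-west, each slice of substrate ages from its own moment of entry until the end of the run. Averaged over the feed, the rule gives 37.1 %. That is within the margin of the tank, so I could not separate them. West I did not count.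

6. The border showed in grey's last step. There the fall was 0.167 min⁻¹, slower than the turnover rate, a ratio of 0.746. With the scatter this was a warning, not a proof. Grey's third reading stands at 0.898 turnovers, and south-east lies beyond it. So I held my south-east figure as likely low.

7. The forecast named north-west, with 30 % in west, 41 % in north-west, 35 % in north-east and 19 % in south-east. It called the decay “first order and independent of partner”. Unlike mine, it separated north-west from the tank.

    coupling partner + protic impurity → quenched reagent (k = 56.0 M⁻¹ min⁻¹)
    target ⇌ isomer of the product B (K = 8.40, k = 0.0870 min⁻¹)
    intermediate ⇌ isomer of the product A (K = 36.0, k = 0.0170 min⁻¹)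
    substrate + coupling partner → intermediate + by-product (k = 38.0 M⁻¹ min⁻¹)
    substrate + target ⇌ idle adduct, settled at all times (K = 60.0 M⁻¹)
    intermediate ⇌ target (K = 2.20, k = 0.330 min⁻¹)

The flask gave north-west as best, with 31.1 % in west, 38.9 % in north-west, 34.7 % in north-east and 25.0 % in south-east. The step from intermediate to target runs both ways, and its relaxation half-life in south-east, both ways together, was 1.44 min, shorter than the 8.0 min of the run. South-east stopped at 3.0 min counts 0.673 turnovers, so the count gives 51.0 %, and that flask held 48.5 %.

The readings stem from a simulated flask on assumed constants.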